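**Retrosynthetic overview**
1. The cyclopentane and the cycloheptane are opened first. The bond from the methyl-bearing quaternary carbon to the ring-fusion CH, and the 1,2-shift that creates the isopropenyl carbon, lead back to the 2,3-epoxide 15 of an eleven-membered (humulene) ring fused to the dihydropyran.
2. The dihydropyran is cut at CH2–C(sp2) and at O–C(sp2). This gives β-hydroxy aldehyde 8 and isobutyrylfilicinic acid 12, which are joined by a reductive, dehydrative [4+2] annulation.
3. Enabling feature: the O–C=C–CH2 unit of the dihydropyran is the cyclic enol ether of a 2-alkylated β-triketone. Its C=C carbon is the doubly activated C–H carbon of the cyclohexanetrione ring, and its O-bearing carbon is the one carbonyl not tied up in the chelated acyl-enol. The CH2 and the tertiary O sit on adjacent carbocycle carbons, which is an aldol (β-hydroxy aldehyde) pattern.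
4. Compound 8 comes from α-humulene by cis-cyanohydroxylation of C6=C7 (nitrile oxide cycloaddition through a temporary isoxazoline), Shi epoxidation of C2=C3 run as a kinetic resolution, and DIBAL-H reduction.
5. Order of ring formation: isoxazoline (temporary), oxirane (temporary), dihydropyran, cycloheptane together with a cyclohexane, then contraction of that cyclohexane to the cyclopentane.

Key step: step 7

Remark: humulene numbering is used in the names: C1H2–C2H=C3(CH3)–C4H2–C5H2–C6H=C7(CH3)–C8H2–C9H=C10H–C11(CH3)2. Compounds 4, 5 and 6 are racemic and are drawn as the enantiomer that is carried on. β-Triketones are drawn in the enol form of the target.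
Assumption: the outer, reactive face of C2=C3 in (6S,7R)-6 is the one that gives the (2R,3R)-oxirane, as in related C6–C7-fused humulenes. If both enantiomers are epoxidised, the two products are diastereomers and are separated at the same point.

Step 1
Reactants: 1 α-humulene; 2 ethyl 2-chloro-2-(hydroxyimino)acetate
Product: 4 (±)-(6S*,7R*)-C6–C7 isoxazoline ester of humulene (ethyl 2-isoxazoline-3-carboxylate; isoxazoline C4 = C6–H; isoxazoline C5 = C7 bearing CH3 and the ring O; 2E and 9E alkenes intact), via ethoxycarbonylformonitrile oxide 3 (not isolated)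
Conditions: 2 added slowly to 1 (3 equiv), KHCO3, EtOAc, 25 °C
Reagents that add atoms: none
Why: In this Huisgen 1,3-dipolar cycloaddition the nitrile oxide adds in a concerted, suprafacial way, so carbon (to C6) and oxygen (to the more substituted C7) arrive syn on the E-alkene and fix the C6/C7 relative configuration (racemic), the electrophilic dipole should choose the most strained and most nucleophilic C6=C7 bond, which also reacts first with peracids, and the excess of 1 suppresses double addition.

Step 2
Reactants: 4 (±)-isoxazoline ester
Product: 6 (±)-(6S*,7R*)-7-hydroxy-6,7-dihydrohumulene-6-carbonitrile, via isoxazoline-3-carboxylic acid 5 (not isolated)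
Conditions: NaOH, EtOH–H2O, 25 °C; 1 M HCl to pH 3, 0 °C; DMF, 95 °C
Reagents that add atoms: none
Why: Saponification followed by thermal decarboxylative fragmentation of the isoxazoline-3-carboxylic acid (the known cis-cyanohydroxylation of olefins) cleaves only C–CO2H and N–O, so C6 and C7 keep their configuration and the temporary ring leaves a β-hydroxy nitrile.

Step 3
Reactants: 6 (±)-hydroxy nitrile
Product: 7 (2R,3R,6S,7R)-2,3-epoxy-7-hydroxy-2,3,6,7-tetrahydrohumulene-6-carbonitrile
Conditions: D-fructose-derived Shi ketone (30 mol %), Oxone (0.6 equiv), K2CO3, Bu4NHSO4 (cat.), MeCN–DMM/aq. borate–EDTA buffer (pH 10.5), 0 °C, stopped near half conversion; chromatography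
Reagents that add atoms: potassium peroxymonosulfate (active part of Oxone) [K+].[O-]S(=O)(=O)OO
Why: In this Shi asymmetric epoxidation, used as a kinetic resolution of a racemic olefin, the chiral dioxirane attacks the face of the E-trisubstituted C2=C3 bond that gives the (2R,3R)-oxirane, a face exposed only in the (6S,7R) enantiomer, so that enantiomer reacts first and is separated from unreacted (6R,7S)-6, which fixes the absolute configuration at C6 and C7 and sets C2 and C3, while the hindered disubstituted C9=C10 bond next to CMe2 reacts more slowly.

Step 4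
Reactants: 7 epoxy hydroxy nitrile
Product: 8 (2R,3R,6R,7R)-2,3-epoxy-7-hydroxy-2,3,6,7-tetrahydrohumulene-6-carbaldehyde
Conditions: DIBAL-H (2.5 equiv), CH2Cl2, −78 °C; aq. Rochelle salt/pH 6 buffer, 0 °C; used without storage
Reagents that add atoms: water O
Why: Partial nitrile reduction with DIBAL-H stops at the N-aluminio imine, which mild hydrolysis converts into the aldehyde, and at −78 °C the trisubstituted epoxide and the alkene are inert and the branched C6 centre is not enolised (the change of descriptor at C6 is only a change of priority).

Step 5
Reactants: 9 phloroglucinol; 10 isobutyryl chloride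
Product: 11 2-methyl-1-(2,4,6-trihydroxyphenyl)propan-1-one
Conditions: AlCl3, PhNO2–CH2Cl2, 50 °C; aq. HCl
Reagents that add atoms: none
Why: This is a Friedel–Crafts C-acylation of the electron-rich arene in which the first acyl group deactivates the ring towards a second, and no stereocentre is formed.

Step 6
Reactants: 11 acylphloroglucinol
Product: 12 isobutyrylfilicinic acid (3,5-dihydroxy-2-isobutyryl-6,6-dimethylcyclohexa-2,4-dien-1-one)
Conditions: NaOMe (3 equiv), MeI (2.1 equiv), MeOH, 0 to 25 °C; aq. HCl
Reagents that add atoms: iodomethane CI
Why: In this base-mediated dearomative C-methylation the second methyl group enters at the carbon that is already methylated and locks the ring as the cyclohexanetrione, a known route to acylfilicinic acids, and no stereocentre is formed.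

Step 7
Reactants: 8 epoxy hydroxy aldehyde; 12 isobutyrylfilicinic acid
Product: 15 (2R,3R,6S,7R)-2,3-epoxyhumulene-fused dihydropyran (pyran O on C7; new CH2 on C6; enol-ether C=C shared with the 2-isobutyryl-3-hydroxy-6,6-dimethylcyclohexadienone ring; O-bearing carbon next to CMe2), via alkylidene triketone 13 (not isolated), via 2-alkyl triketone 14 (not isolated)
Conditions: 8, 12 (1.05 equiv), Hantzsch ester (1.1 equiv), L-proline (20 mol %), CH2Cl2, 25 °C; then PPTS (10 mol %), 4 Å MS, 25 °C, same flask
Reagents that add atoms: none
Why: Proposed new method: the ring C–H carbon of 12 that lies between two carbonyls condenses with the aldehyde of 8 (proline iminium, Knoevenagel) to give 13, the Hantzsch ester transfers hydride to the exocyclic carbon to give 14 (new CH2–C bond), and the tertiary C7–OH then adds to the adjacent free ring carbonyl and the hemiketal loses water (new O–C bond), which amounts to a reductive, dehydrative [4+2] annulation. The closest known reaction types are the organocatalytic three-component reductive alkylation of cyclic 1,3-diones with aldehydes and Hantzsch ester, and the acid-catalysed cyclodehydration of 2-(3-hydroxyalkyl)-1,3-diones, and merging them on a β-hydroxy aldehyde is the new element. The only ring closed is the dihydropyran, by 6-exo-trig addition of the hydroxyl to the ketone followed by elimination to the endocyclic enol ether. No stereocentre is created: the C7–O bond is never broken because PPTS is too weak to ionise the tertiary alcohol, and C6 should be retained because condensation and irreversible hydride transfer outrun enamine or dienol formation at the branched carbon. The step needs C- rather than O-alkylation (secured by the condensation/reduction manifold) and closure on the carbonyl next to CMe2 (secured because the other flanking carbonyl is locked as the hydrogen-bonded enol of the acyl-triketone, so that E/Z isomers of 13 and any hemiketal isomers equilibrate and drain into the chelated product). It also needs interception of 13 before a second molecule of 12, the C9=C10 alkene, retro-aldol cleavage or β-elimination can consume it (secured by having the hydride donor present from the start), and the epoxide should survive because the medium never exceeds the acidity of the triketone and pyridinium ion.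

Step 8
Reactants: 15 epoxy dihydropyran
Product: 16 target CNP0510355.1
Conditions: p-TsOH·H2O (0.2 equiv), CH2Cl2, 0 to 25 °C
Reagents that add atoms: none
Why: This is a transannular cation–olefin cyclisation with Wagner–Meerwein shift of the type known for humulene epoxides, in which the protonated oxirane opens at tertiary C3, C9=C10 attacks C3 from the face opposite the leaving oxygen (closing the cycloheptane and a cyclohexane), C1 migrates from C11 to C10 (contraction to the cyclopentane) and a methyl proton is lost to give the isopropenyl group, so that C2–O is retained (OH cis to the angular methyl), C3 is inverted, and C9 and C10 are set by syn addition across the E-alkene within the folded macrocycle.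

**Compound list**
1 | α-humulene, (1E,4E,8E)-2,6,6,9-tetramethylcycloundeca-1,4,8-triene | C/C1=C\CC/C(C)=C/CC(C)(C)/C=C/C1 | starting material
2 | ethyl 2-chloro-2-(hydroxyimino)acetate | CCOC(=O)C(Cl)=NO | starting material
3 | ethoxycarbonylformonitrile oxide | CCOC(=O)C#[N+][O-] | intermediate
4 | (±)-(6S*,7R*)-C6–C7 isoxazoline ester of humulene | CCOC(=O)C1=NO[C@]2(C)C/C=C/C(C)(C)C/C=C(C)/CC[C@@H]12 | intermediate
5 | (±)-isoxazoline-3-carboxylic acid derived from 4 | OC(=O)C1=NO[C@]2(C)C/C=C/C(C)(C)C/C=C(C)/CC[C@@H]12 | intermediate
6 | (±)-(6S*,7R*)-7-hydroxy-6,7-dihydrohumulene-6-carbonitrile | N#C[C@@H]1CC/C(C)=C/CC(C)(C)/C=C/C[C@@]1(C)O | intermediate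
7 | (2R,3R,6S,7R)-2,3-epoxy-7-hydroxy-2,3,6,7-tetrahydrohumulene-6-carbonitrile | N#C[C@@H]1CC[C@@]2(C)O[C@@H]2CC(C)(C)/C=C/C[C@@]1(C)O | intermediate
8 | (2R,3R,6R,7R)-2,3-epoxy-7-hydroxy-2,3,6,7-tetrahydrohumulene-6-carbaldehyde | O=C[C@@H]1CC[C@@]2(C)O[C@@H]2CC(C)(C)/C=C/C[C@@]1(C)O | intermediate
9 | phloroglucinol | Oc1cc(O)cc(O)c1 | starting material
10 | isobutyryl chloride | CC(C)C(=O)Cl | starting material
11 | 2-methyl-1-(2,4,6-trihydroxyphenyl)propan-1-one | CC(C)C(=O)c1c(O)cc(O)cc1O | intermediate
12 | isobutyrylfilicinic acid | CC(C)C(=O)C1=C(O)C=C(O)C(C)(C)C1=O | intermediate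
13 | alkylidene triketone (Knoevenagel adduct of 8 and 12, E/Z not fixed) | CC(C)C(=O)C1=C(O)C(=C[C@@H]2CC[C@@]3(C)O[C@@H]3CC(C)(C)/C=C/C[C@@]2(C)O)C(=O)C(C)(C)C1=O | intermediate
14 | 2-alkyl triketone with free tertiary alcohol | CC(C)C(=O)C1=C(O)C(C[C@@H]2CC[C@@]3(C)O[C@@H]3CC(C)(C)/C=C/C[C@@]2(C)O)=C(O)C(C)(C)C1=O | intermediate
15 | (2R,3R,6S,7R)-2,3-epoxyhumulene-fused dihydropyran | CC(C)C(=O)C1=C(O)C2=C(O[C@]3(C)C/C=C/C(C)(C)C[C@H]4O[C@]4(C)CC[C@H]3C2)C(C)(C)C1=O | intermediate
16 | target CNP0510355.1 | C=C(C)[C@@H]1C[C@@H](O)[C@]2(C)CC[C@H]3CC4=C(O[C@]3(C)C[C@@H]12)C(C)(C)C(=O)C(C(=O)C(C)C)=C4O | target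

Total step count: 8. Longest linear sequence: 6 (steps 1, 2, 3, 4, 7, 8).

**Steps most likely to fail**

Step 7 (labelled step).
- What may go wrong: retro-aldol ring opening; loss of the tertiary hydroxyl by β-elimination at the aldehyde or alkylidene stage; epimerisation at C6; capture of the alkylidene by a second triketone or by the C9=C10 alkene; or closure of the hydroxyl on the wrong carbonyl.
- Fallback (known chemistry, the two bonds made one after the other): it sets out from 7. The tertiary alcohol is silylated (TESOTf, 2,6-lutidine, CH2Cl2, −78 °C) to the triethylsilyl ether F1. DIBAL-H then gives the silyloxy aldehyde F2. The established three-component reductive alkylation with 12, Hantzsch ester and proline gives the silyl-protected 2-alkyl triketone F3. Buffered fluoride (TBAF, AcOH) frees 14, which is cyclodehydrated in a separate acid-catalysed step (PPTS, 4 Å MS). The sequence comes back to the route at 15.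

Step 1.
- What may go wrong: poor site selectivity between C6=C7 and C2=C3, double addition, and dimerisation of the dipole.
- Fallback: it sets out from 1 and uses the established preference of electrophilic oxygen transfer for C6=C7.
  - Shi mono-epoxidation with the D-fructose ketone gives the (6R,7R)-6,7-epoxide F4, which also makes the series non-racemic.
  - PhSeSePh/NaBH4 in EtOH opens it at C6 with inversion to the hydroxy selenide F5.
  - H2O2 triggers selenoxide syn-elimination towards C5 and gives the tertiary allylic alcohol F6.
  - BrCH2SiMe2Cl/imidazole gives the (bromomethyl)dimethylsilyl ether F7.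
  - Bu3SnH/AIBN closes the 1,2-oxasilolane F8 by a silicon-tethered 5-exo-trig radical cyclisation, with the two macrocycle chains trans on the new ring.
  - Tamao–Kumada oxidation (H2O2, KF, KHCO3) gives the 1,3-diol F9.
  - A second Shi epoxidation at C2=C3 gives the epoxy diol F10.
  - TEMPO/PhI(OAc)2 oxidises only the primary alcohol, and the sequence comes back to the route at 8.

Step 3.
- What may go wrong: too small a rate difference between the two enantiomers, and over-oxidation at C9=C10.
- Fallback: it sets out from 5, which is isolated this time and resolved classically by crystallising its salt F11 with the appropriate 1-phenylethylamine enantiomer (the one with which the wanted acid crystallises first). Acidification returns enantiopure 5, and heating in DMF gives enantiopure 6. Substrate-controlled peripheral epoxidation with mCPBA/NaHCO3 comes back to the route at 7.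

**Further compounds**
F1 | step 7 | triethylsilyl ether of 7 | N#C[C@@H]1CC[C@@]2(C)O[C@@H]2CC(C)(C)/C=C/C[C@@]1(C)O[Si](CC)(CC)CC
F2 | step 7 | triethylsilyl ether of 8 | O=C[C@@H]1CC[C@@]2(C)O[C@@H]2CC(C)(C)/C=C/C[C@@]1(C)O[Si](CC)(CC)CC
F3 | step 7 | triethylsilyl ether of 14 | CC(C)C(=O)C1=C(O)C(C[C@@H]2CC[C@@]3(C)O[C@@H]3CC(C)(C)/C=C/C[C@@]2(C)O[Si](CC)(CC)CC)=C(O)C(C)(C)C1=O
F4 | step 1 | (6R,7R)-humulene 6,7-epoxide | C[C@@]12C/C=C/C(C)(C)C/C=C(C)/CC[C@H]1O2
F5 | step 1 | (6S,7R)-6-(phenylselanyl)-6,7-dihydrohumulen-7-ol | O[C@]1(C)C/C=C/C(C)(C)C/C=C(C)/CC[C@@H]1[Se]c2ccccc2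
F6 | step 1 | (7R)-tertiary allylic alcohol with 2E,5E,9E alkenes | O[C@]1(C)C/C=C/C(C)(C)C/C=C(C)/C/C=C/1
F7 | step 1 | (bromomethyl)dimethylsilyl ether of F6 | BrC[Si](C)(C)O[C@]1(C)C/C=C/C(C)(C)C/C=C(C)/C/C=C/1
F8 | step 1 | C6–C7-fused 2,2-dimethyl-1,2-oxasilolane | C[Si]1(C)C[C@@H]2CC/C(C)=C/CC(C)(C)/C=C/C[C@@]2(C)O1
F9 | step 1 | (6S,7R)-6-(hydroxymethyl)-6,7-dihydrohumulen-7-ol | OC[C@@H]1CC/C(C)=C/CC(C)(C)/C=C/C[C@@]1(C)O
F10 | step 1 | (2R,3R,6S,7R)-2,3-epoxide of F9 | OC[C@@H]1CC[C@@]2(C)O[C@@H]2CC(C)(C)/C=C/C[C@@]1(C)O
F11 | step 3 | 1-phenylethylammonium salt of (6S,7R)-5 (configuration of the amine not encoded in the SMILES) | [O-]C(=O)C1=NO[C@]2(C)C/C=C/C(C)(C)C/C=C(C)/CC[C@@H]12.CC([NH3+])c1ccccc1
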